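Of the 8 mM of second nucleophile charged in the midnight run, other capture product holds 7.28 mM, so 0.720 mM is left over, and you can read that as second nucleophile lost to decomposition rather than to capture. That matters for a simple reason. Both nucleophiles draw on one intermediate, so its concentration cancels: at a fixed temperature, target forms per other capture product in proportion to [first nucleophile]/[second nucleophile] at that moment.

| setting | dusk | spring | midnight | larch | cedar | birch | elm |
|---|---|---|---|---|---|---|---|
| starting material | 10 mM | 5 mM | 20 mM | 10 mM (fed, over 15 h) | 10 mM (in portions, 5, over 15 h) | 10 mM | 10 mM (fed, over 15 h) |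
| first nucleophile | 5 mM | 5 mM | 5 mM | 5.00 mM | 5.00 mM | 5.00 mM (fed, over 15 h) | 5.00 mM |
| second nucleophile | 8 mM | 8 mM | 8 mM | 8.00 mM | 8.00 mM | 8.00 mM | 8.00 mM |
| temperature | 45 °C | 60 °C | 45 °C |  | 60 °C | 60 °C | 60 °C |
| remark | run made earlier | run made earlier | run made earlier | the addition at 30 °C, then warmed to 60 °C; the feed brings no volume worth counting | first portion at the start, last at 15 h | all else is in the flask from the start; the feed brings no volume worth counting | all else is in the flask from the start; the feed brings no volume worth counting |
| time |  |  |  | 40 h | 40 h | 40 h | 40 h |

- dusk (time / h: target / %, other capture product / %): 6.00: 26.6, 48.6; 15.0: 28.7, 51.6; 30.0: 29.8, 51.3; 96.0: 27.7, 51.1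
- spring (time / h: target / %, other capture product / %): 8.00: 23.4, 49.3; 15.0: 22.5, 51.0; 25.0: 20.1, 49.3; 30.0: 23.2, 49.1
- midnight (time / h: target / %, other capture product / %): 5.00: 23.5, 35.8; 12.0: 24.9, 37.2; 30.0: 25.3, 35.9; 60.0: 22.8, 36.6

(each reading ± 1 percentage point)

- the analysis behind the earlier runs scatters by 1 percentage point, standard deviation
- on the list of suspects stand: starting material -> intermediate; first nucleophile + intermediate -> target; second nucleophile + intermediate -> other capture product; intermediate -> solvolysis product; second nucleophile -> decomposed reagent; intermediate -> side product

In the spring run, at 60 °C, the summed readings give 0.449 target per other capture product on a charged ratio of 0.625. So I read 0.718 as an apparent selectivity factor, the target formed per other capture product for each unit of charged [first nucleophile]/[second nucleophile]. It is a reading on the charged ratio, not on the ratio the intermediate met as the second nucleophile decomposed.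

My own reckoning gives a direction and one number. Everything charged at once at 60 °C means a share near 31.0 %. Feeding starting material gives the second nucleophile time to decompose, so the ratio should climb in elm; feeding first nucleophile should sink it in birch. I commit to elm on top and birch at the bottom.

1. the flask with the highest share of target in target plus other capture product ("all alike" if they lie within 1.5 percentage points) (larch / cedar / birch / elm / all alike)
2. share of target in target plus other capture product at the end, larch
3. share of target in target plus other capture product at the end, cedar
4. share of target in target plus other capture product at the end, birch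
5. share of target in target plus other capture product at the end, elm

The forecast named elm, with 37 % for larch, 45 % for cedar, 5 % for birch and 46 % for elm: “Slow feeding at 60 °C lets the second nucleophile decay first”.

The flasks give elm as highest, with larch at 35.7 %, cedar at 71.0 %, birch at 2.83 % and elm at 78.5 %.

    starting material → intermediate (k = 2.20 h⁻¹, Ea = 92.0 kJ mol⁻¹)
    first nucleophile + intermediate → target (k = 1400 M⁻¹ h⁻¹, Ea = 49.0 kJ mol⁻¹)
    second nucleophile + intermediate → other capture product (k = 2600 M⁻¹ h⁻¹, Ea = 56.0 kJ mol⁻¹)
    intermediate → solvolysis product (k = 4.30 h⁻¹, Ea = 91.0 kJ mol⁻¹)
    second nucleophile → decomposed reagent (k = 0.490 h⁻¹, Ea = 117 kJ mol⁻¹)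
    intermediate → side product (k = 3.00 h⁻¹, Ea = 97.0 kJ mol⁻¹)
    (constants at 60 °C)

Elm's 78.5 % stands against the forecast's 46 %. At the end of elm, decomposed reagent stands at 7.08 mM out of 8.00 mM of second nucleophile charged, with target at 33.4 % and other capture product at 9.16 %. Their quotient, 3.65, on the charged ratio of 0.625 gives elm an apparent selectivity factor of 5.84, against 0.718 in the spring run on that same charged ratio. In birch, target at 1.53 % and other capture product at 52.6 % give, by the same division, 0.0465.

The data were computed with made-up constants; noise was put on by code.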